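**Retrosynthetic overview**
- Unit 1 is the 5,7-dihydroxy-4'-methoxyflavone half and unit 2 the 5-hydroxy-7-methoxyflavone half. The strategy rests on ring B of unit 2, a 1,4-phenylene that carries only the ether oxygen to C8 of unit 1 (at C4') and, para to it, C1' bonded to C2 of the second pyranone. It is cut at C2'–C3' and C4'–C5' into methyl coumalate (C1', C2', C5', C6' and the future pyranone C2) and the aryloxyacetylene of ring A of unit 1 (C3', C4'), so the ether flanked by two ortho oxygens is never made by aryl C–O coupling.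
- Ring A of unit 1 and the ether oxygen come from 2,4,6-trihydroxybenzaldehyde (two benzyl ethers, one MOM ether, Baeyer–Villiger oxidation); the phenol becomes the ynol ether with trichloroethylene and n-BuLi.
- After ring B of unit 2 is made, the ester is carried as CH2OTBS while MOM-directed lithiation, ynone formation and 6-endo closure build the pyranone of unit 1.
- The benzylic carbon is then raised to the aldehyde, condensed with mono-benzylated 2,6-dihydroxy-4-methoxyacetophenone and closed oxidatively to the pyranone of unit 2; one hydrogenolysis frees the three phenols.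
- Ring order: ring B of unit 2 (step 6), pyranone of unit 1 (step 11), pyranone of unit 2 (step 15); ring A and ring B of unit 1 and ring A of unit 2 come from the starting materials.

Key step: step 6

Remark: the target has no stereocentre; compounds 13, 20 and 28 are transient racemates, and alkenes 8 and 27 are single E isomers.

**Step 1**
Reactants: 1 2,4,6-trihydroxybenzaldehyde
Product: 2 2,4-bis(benzyloxy)-6-hydroxybenzaldehyde
Conditions: BnBr (2.1 equiv), K2CO3, DMF, 0 °C → rt
Reagents that add atoms: benzyl bromide, BrCc1ccccc1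
Why: Williamson etherification should stop after two alkylations because the last phenol is hydrogen-bonded to the aldehyde and is the least nucleophilic.

**Step 2**
Reactants: 2 2,4-bis(benzyloxy)-6-hydroxybenzaldehyde
Product: 3 2,4-bis(benzyloxy)-6-(methoxymethoxy)benzaldehyde
Conditions: MOMCl, i-Pr2NEt, CH2Cl2, 0 → 40 °C
Reagents that add atoms: chloromethyl methyl ether, COCCl
Why: O-alkylation of the chelated phenol with the reactive α-chloro ether (MOM acetal formation) should mark this one oxygen as the later pyranone oxygen and lithiation director.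

**Step 3**
Reactants: 3 2,4-bis(benzyloxy)-6-(methoxymethoxy)benzaldehyde
Product: 5 2,4-bis(benzyloxy)-6-(methoxymethoxy)phenol, via aryl formate 4 (not isolated)
Conditions: mCPBA, CH2Cl2, 0 °C → rt; then K2CO3 (0.2 equiv), MeOH, 0 °C, argon
Reagents that add atoms: 3-chloroperoxybenzoic acid, O=C(OO)c1cccc(Cl)c1
Why: Baeyer–Villiger (Dakin-type) oxidation should proceed with migration of the very electron-rich aryl group in preference to hydrogen, and the formate is cleaved by mild methanolysis.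

**Step 4**
Reactants: 5 2,4-bis(benzyloxy)-6-(methoxymethoxy)phenol; 6 trichloroethylene
Product: 8 1,5-bis(benzyloxy)-2-{[(E)-1,2-dichloroethenyl]oxy}-3-(methoxymethoxy)benzene, via dichloroacetylene 7 (not isolated)
Conditions: K2CO3, DMF, 70 °C, argon
Reagents that add atoms: none
Why: Base-induced dehydrochlorination of trichloroethylene gives dichloroacetylene, and anti addition of the phenoxide and a proton across it should give the E dichlorovinyl ether (known phenol dichlorovinylation).

**Step 5**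
Reactants: 8 1,5-bis(benzyloxy)-2-{[(E)-1,2-dichloroethenyl]oxy}-3-(methoxymethoxy)benzene
Product: 11 1,5-bis(benzyloxy)-2-(ethynyloxy)-3-(methoxymethoxy)benzene, via chloroethynyl ether 9 (not isolated), via lithium aryloxyacetylide 10 (not isolated)
Conditions: n-BuLi (2.3 equiv), THF, −78 → −40 °C; then H2O, −78 °C; used at once in step 6
Reagents that add atoms: none
Why: Greene-type ynol ether synthesis: dehydrochlorination by the first equivalent of n-BuLi, chlorine–lithium exchange by the second, and a basic water quench should give the terminal ynol ether without acid-induced hydration.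

**Step 6**
Reactants: 11 1,5-bis(benzyloxy)-2-(ethynyloxy)-3-(methoxymethoxy)benzene; 12 methyl coumalate
Product: 14 methyl 4-[2,4-bis(benzyloxy)-6-(methoxymethoxy)phenoxy]benzoate, via bridged lactone adduct 13 (not isolated)
Conditions: 12 (2 equiv), BHT (cat.), PhMe, 100 °C, sealed tube, argon
Reagents that add atoms: none
Why: The electron-poor diene C3=C4–C5=C6 of 12 and the electron-rich alkyne of 11 should combine in an inverse-electron-demand Diels–Alder reaction, a known reaction type for methyl coumalate with enol ethers, ketene acetals and heteroatom-substituted alkynes. Bonding is asynchronous: the terminal CH carbon of 11, the nucleophilic end of the ynol ether, attacks C6 of 12, the position conjugated to both the ester and the lactone carbonyl, and the aryloxy carbon then bonds to C3 to give bridged lactone 13. Ring B of unit 2 is thus closed by intermolecular [4+2] cycloaddition (bonds C2'–C3' and C4'–C5'), and retro-[4+2] loss of CO2 from 13 gives the benzene ring at the right oxidation level without an oxidant. No stereocentre survives, because the two bridgehead centres of 13 become sp2 on aromatisation. The selectivity needed is para over meta orientation, secured by this polarity match, and cycloaddition over self-reaction of 11, favoured because an aryl ynol ether has no β-hydrogen for retro-ene ketene formation and 12 is used in excess. The doubly ortho-substituted aryl ring is twisted out of conjugation with the ether oxygen, which should leave the lone pair to raise the alkyne HOMO enough for reaction near 100 °C.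

**Step 7**
Reactants: 14 methyl 4-[2,4-bis(benzyloxy)-6-(methoxymethoxy)phenoxy]benzoate
Product: 15 {4-[2,4-bis(benzyloxy)-6-(methoxymethoxy)phenoxy]phenyl}methanol
Conditions: LiAlH4, THF, 0 °C
Reagents that add atoms: none
Why: Hydride reduction of the ester to the primary alcohol removes the only group that would not tolerate the later aryllithium, and the ethers and the acetal are inert to it.

**Step 8**
Reactants: 15 {4-[2,4-bis(benzyloxy)-6-(methoxymethoxy)phenoxy]phenyl}methanol
Product: 16 ({4-[2,4-bis(benzyloxy)-6-(methoxymethoxy)phenoxy]benzyl}oxy)(tert-butyl)dimethylsilane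
Conditions: TBSCl, imidazole, DMF, rt
Reagents that add atoms: tert-butyldimethylsilyl chloride, CC(C)(C)[Si](C)(C)Cl
Why: Standard silylation of a primary alcohol masks the acidic OH before metalation.

**Step 9**
Reactants: 17 3-(4-methoxyphenyl)propiolic acid
Product: 18 N-methoxy-3-(4-methoxyphenyl)-N-methylprop-2-ynamide
Conditions: MeNH(OMe)·HCl, EDC·HCl, N-methylmorpholine, CH2Cl2, 0 °C → rt
Reagents that add atoms: N,O-dimethylhydroxylamine hydrochloride, CNOC.Cl
Why: Carbodiimide amide coupling at low temperature should give the Weinreb amide, with 1,2-acylation faster than conjugate addition of the weakly nucleophilic amine.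

**Step 10**
Reactants: 16 ({4-[2,4-bis(benzyloxy)-6-(methoxymethoxy)phenoxy]benzyl}oxy)(tert-butyl)dimethylsilane; 18 N-methoxy-3-(4-methoxyphenyl)-N-methylprop-2-ynamide
Product: 21 1-[4,6-bis(benzyloxy)-3-(4-{[(tert-butyldimethylsilyl)oxy]methyl}phenoxy)-2-(methoxymethoxy)phenyl]-3-(4-methoxyphenyl)prop-2-yn-1-one, via aryllithium 19 (not isolated), via lithium hemiaminal adduct 20 (not isolated)
Conditions: n-BuLi, TMEDA, THF, −20 → 0 °C; then 18, −78 → −40 °C; AcOH, −78 °C
Reagents that add atoms: none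
Why: Directed ortho-metalation should occur at the CH of ring A of unit 1 that lies between the chelating OMOM group and a benzyloxy group rather than at the CH between two benzyloxy groups, and Weinreb acyl substitution stops at the ketone because adduct 20 is a stable chelate until the cold acidic quench.

**Step 11**
Reactants: 21 1-[4,6-bis(benzyloxy)-3-(4-{[(tert-butyldimethylsilyl)oxy]methyl}phenoxy)-2-(methoxymethoxy)phenyl]-3-(4-methoxyphenyl)prop-2-yn-1-one
Product: 23 5,7-bis(benzyloxy)-8-[4-(hydroxymethyl)phenoxy]-2-(4-methoxyphenyl)-4H-chromen-4-one, via free hydroxy ynone 22 (not isolated)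
Conditions: TsOH·H2O, THF/H2O (9:1), 50 °C; then DMAP (cat.), DMF, 40 °C
Reagents that add atoms: none
Why: Acid hydrolysis of the MOM acetal and the silyl ether frees the only phenol ortho to the ynone, and DMAP-catalysed 6-endo-dig oxa-Michael cyclisation should then give the 8-aryloxyflavone and not an aurone or the 6-aryloxy isomer.

**Step 12**
Reactants: 23 5,7-bis(benzyloxy)-8-[4-(hydroxymethyl)phenoxy]-2-(4-methoxyphenyl)-4H-chromen-4-one
Product: 24 4-{[5,7-bis(benzyloxy)-2-(4-methoxyphenyl)-4-oxo-4H-chromen-8-yl]oxy}benzaldehyde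
Conditions: Dess–Martin periodinane, CH2Cl2, rt
Reagents that add atoms: none
Why: Dess–Martin oxidation of the benzylic alcohol should stop at the aldehyde and leave the flavone and the ethers untouched.

**Step 13**
Reactants: 25 1-(2,6-dihydroxy-4-methoxyphenyl)ethanone
Product: 26 1-[2-(benzyloxy)-6-hydroxy-4-methoxyphenyl]ethanone
Conditions: BnBr (1.05 equiv), K2CO3, acetone, reflux
Reagents that add atoms: benzyl bromide, BrCc1ccccc1
Why: Williamson mono-benzylation of the symmetrical diphenol should stop after one alkylation because the remaining OH is then locked in a hydrogen bond to the ketone.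

**Step 14**
Reactants: 24 4-{[5,7-bis(benzyloxy)-2-(4-methoxyphenyl)-4-oxo-4H-chromen-8-yl]oxy}benzaldehyde; 26 1-[2-(benzyloxy)-6-hydroxy-4-methoxyphenyl]ethanone
Product: 27 5,7-bis(benzyloxy)-8-(4-{(E)-3-[2-(benzyloxy)-6-hydroxy-4-methoxyphenyl]-3-oxoprop-1-en-1-yl}phenoxy)-2-(4-methoxyphenyl)-4H-chromen-4-one
Conditions: KOH, EtOH/THF, rt
Reagents that add atoms: none
Why: Claisen–Schmidt condensation of the methyl ketone enolate with the non-enolisable aldehyde, followed by base-induced dehydration of the aldol, should give the conjugated E chalcone.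

**Step 15**
Reactants: 27 5,7-bis(benzyloxy)-8-(4-{(E)-3-[2-(benzyloxy)-6-hydroxy-4-methoxyphenyl]-3-oxoprop-1-en-1-yl}phenoxy)-2-(4-methoxyphenyl)-4H-chromen-4-one
Product: 29 5,7-bis(benzyloxy)-8-{4-[5-(benzyloxy)-7-methoxy-4-oxo-4H-chromen-2-yl]phenoxy}-2-(4-methoxyphenyl)-4H-chromen-4-one, via flavanone 28 (not isolated)
Conditions: I2 (0.1 equiv), DMSO, 120 °C
Reagents that add atoms: none
Why: Iodine-catalysed oxidative cyclisation of a 2'-hydroxychalcone (oxa-Michael closure, α-iodination, loss of HI) should give the flavone, with DMSO as the terminal oxidant that regenerates iodine.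

**Step 16**
Reactants: 29 5,7-bis(benzyloxy)-8-{4-[5-(benzyloxy)-7-methoxy-4-oxo-4H-chromen-2-yl]phenoxy}-2-(4-methoxyphenyl)-4H-chromen-4-one
Product: 30 5,7-dihydroxy-8-[4-(5-hydroxy-7-methoxy-4-oxo-4H-chromen-2-yl)phenoxy]-2-(4-methoxyphenyl)-4H-chromen-4-one
Conditions: H2 (1 atm), 10% Pd/C, THF/MeOH, rt
Reagents that add atoms: none
Why: Catalytic hydrogenolysis should cleave the three benzyl ethers and leave the diaryl ether, the two methyl ethers and the flavone double bonds intact.

**Compound list**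
1 | 2,4,6-trihydroxybenzaldehyde | O=Cc1c(O)cc(O)cc1O | starting material
2 | 2,4-bis(benzyloxy)-6-hydroxybenzaldehyde | O=Cc1c(O)cc(OCc2ccccc2)cc1OCc1ccccc1 | intermediate
3 | 2,4-bis(benzyloxy)-6-(methoxymethoxy)benzaldehyde | O=Cc1c(OCOC)cc(OCc2ccccc2)cc1OCc1ccccc1 | intermediate
4 | 2,4-bis(benzyloxy)-6-(methoxymethoxy)phenyl formate (not isolated) | O=COc1c(OCOC)cc(OCc2ccccc2)cc1OCc1ccccc1 | intermediate
5 | 2,4-bis(benzyloxy)-6-(methoxymethoxy)phenol | Oc1c(OCOC)cc(OCc2ccccc2)cc1OCc1ccccc1 | intermediate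
6 | trichloroethylene | ClC=C(Cl)Cl | starting material
7 | dichloroacetylene (not isolated) | ClC#CCl | intermediate
8 | 1,5-bis(benzyloxy)-2-{[(E)-1,2-dichloroethenyl]oxy}-3-(methoxymethoxy)benzene | Cl/C=C(/Cl)Oc1c(OCOC)cc(OCc2ccccc2)cc1OCc1ccccc1 | intermediate
9 | 1,5-bis(benzyloxy)-2-[(chloroethynyl)oxy]-3-(methoxymethoxy)benzene (not isolated) | ClC#COc1c(OCOC)cc(OCc2ccccc2)cc1OCc1ccccc1 | intermediate
10 | lithium 2-[2,4-bis(benzyloxy)-6-(methoxymethoxy)phenoxy]ethynide (not isolated) | [Li]C#COc1c(OCOC)cc(OCc2ccccc2)cc1OCc1ccccc1 | intermediate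
11 | 1,5-bis(benzyloxy)-2-(ethynyloxy)-3-(methoxymethoxy)benzene | C#COc1c(OCOC)cc(OCc2ccccc2)cc1OCc1ccccc1 | intermediate
12 | methyl coumalate (methyl 2-oxo-2H-pyran-5-carboxylate) | COC(=O)c1ccc(=O)oc1 | starting material
13 | methyl 8-[2,4-bis(benzyloxy)-6-(methoxymethoxy)phenoxy]-3-oxo-2-oxabicyclo[2.2.2]octa-5,7-diene-6-carboxylate (racemic, not isolated) | COC(=O)C1=CC2C(=O)OC1C=C2Oc1c(OCOC)cc(OCc2ccccc2)cc1OCc1ccccc1 | intermediate
14 | methyl 4-[2,4-bis(benzyloxy)-6-(methoxymethoxy)phenoxy]benzoate | COC(=O)c1ccc(Oc2c(OCOC)cc(OCc3ccccc3)cc2OCc2ccccc2)cc1 | intermediate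
15 | {4-[2,4-bis(benzyloxy)-6-(methoxymethoxy)phenoxy]phenyl}methanol | OCc1ccc(Oc2c(OCOC)cc(OCc3ccccc3)cc2OCc2ccccc2)cc1 | intermediate
16 | ({4-[2,4-bis(benzyloxy)-6-(methoxymethoxy)phenoxy]benzyl}oxy)(tert-butyl)dimethylsilane | CC(C)(C)[Si](C)(C)OCc1ccc(Oc2c(OCOC)cc(OCc3ccccc3)cc2OCc2ccccc2)cc1 | intermediate
17 | 3-(4-methoxyphenyl)propiolic acid | COc1ccc(C#CC(=O)O)cc1 | starting material
18 | N-methoxy-3-(4-methoxyphenyl)-N-methylprop-2-ynamide | COc1ccc(C#CC(=O)N(C)OC)cc1 | intermediate
19 | [4,6-bis(benzyloxy)-3-(4-{[(tert-butyldimethylsilyl)oxy]methyl}phenoxy)-2-(methoxymethoxy)phenyl]lithium (not isolated) | CC(C)(C)[Si](C)(C)OCc1ccc(Oc2c(OCOC)c([Li])c(OCc3ccccc3)cc2OCc2ccccc2)cc1 | intermediate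
20 | lithium 1-[4,6-bis(benzyloxy)-3-(4-{[(tert-butyldimethylsilyl)oxy]methyl}phenoxy)-2-(methoxymethoxy)phenyl]-1-[methoxy(methyl)amino]-3-(4-methoxyphenyl)prop-2-yn-1-olate (racemic, not isolated) | CC(C)(C)[Si](C)(C)OCc1ccc(Oc2c(OCOC)c(C(O[Li])(N(C)OC)C#Cc3ccc(OC)cc3)c(OCc3ccccc3)cc2OCc2ccccc2)cc1 | intermediate
21 | 1-[4,6-bis(benzyloxy)-3-(4-{[(tert-butyldimethylsilyl)oxy]methyl}phenoxy)-2-(methoxymethoxy)phenyl]-3-(4-methoxyphenyl)prop-2-yn-1-one | CC(C)(C)[Si](C)(C)OCc1ccc(Oc2c(OCOC)c(C(=O)C#Cc3ccc(OC)cc3)c(OCc3ccccc3)cc2OCc2ccccc2)cc1 | intermediate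
22 | 1-{4,6-bis(benzyloxy)-2-hydroxy-3-[4-(hydroxymethyl)phenoxy]phenyl}-3-(4-methoxyphenyl)prop-2-yn-1-one (not isolated) | OCc1ccc(Oc2c(O)c(C(=O)C#Cc3ccc(OC)cc3)c(OCc3ccccc3)cc2OCc2ccccc2)cc1 | intermediate
23 | 5,7-bis(benzyloxy)-8-[4-(hydroxymethyl)phenoxy]-2-(4-methoxyphenyl)-4H-chromen-4-one | COc1ccc(-c2cc(=O)c3c(OCc4ccccc4)cc(OCc4ccccc4)c(Oc4ccc(CO)cc4)c3o2)cc1 | intermediate
24 | 4-{[5,7-bis(benzyloxy)-2-(4-methoxyphenyl)-4-oxo-4H-chromen-8-yl]oxy}benzaldehyde | COc1ccc(-c2cc(=O)c3c(OCc4ccccc4)cc(OCc4ccccc4)c(Oc4ccc(C=O)cc4)c3o2)cc1 | intermediate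
25 | 1-(2,6-dihydroxy-4-methoxyphenyl)ethanone | CC(=O)c1c(O)cc(OC)cc1O | starting material
26 | 1-[2-(benzyloxy)-6-hydroxy-4-methoxyphenyl]ethanone | CC(=O)c1c(O)cc(OC)cc1OCc1ccccc1 | intermediate
27 | 5,7-bis(benzyloxy)-8-(4-{(E)-3-[2-(benzyloxy)-6-hydroxy-4-methoxyphenyl]-3-oxoprop-1-en-1-yl}phenoxy)-2-(4-methoxyphenyl)-4H-chromen-4-one | COc1ccc(-c2cc(=O)c3c(OCc4ccccc4)cc(OCc4ccccc4)c(Oc4ccc(/C=C/C(=O)c5c(O)cc(OC)cc5OCc5ccccc5)cc4)c3o2)cc1 | intermediate
28 | 5,7-bis(benzyloxy)-8-{4-[5-(benzyloxy)-7-methoxy-4-oxochroman-2-yl]phenoxy}-2-(4-methoxyphenyl)-4H-chromen-4-one (racemic, not isolated) | COc1ccc(-c2cc(=O)c3c(OCc4ccccc4)cc(OCc4ccccc4)c(Oc4ccc(C5CC(=O)c6c(OCc7ccccc7)cc(OC)cc6O5)cc4)c3o2)cc1 | intermediate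
29 | 5,7-bis(benzyloxy)-8-{4-[5-(benzyloxy)-7-methoxy-4-oxo-4H-chromen-2-yl]phenoxy}-2-(4-methoxyphenyl)-4H-chromen-4-one | COc1ccc(-c2cc(=O)c3c(OCc4ccccc4)cc(OCc4ccccc4)c(Oc4ccc(-c5cc(=O)c6c(OCc7ccccc7)cc(OC)cc6o5)cc4)c3o2)cc1 | intermediate
30 | 5,7-dihydroxy-8-[4-(5-hydroxy-7-methoxy-4-oxo-4H-chromen-2-yl)phenoxy]-2-(4-methoxyphenyl)-4H-chromen-4-one (CNP0124888.0) | COc1ccc(-c2cc(=O)c3c(O)cc(O)c(Oc4ccc(-c5cc(=O)c6c(O)cc(OC)cc6o5)cc4)c3o2)cc1 | target

**Totals**
Total step count: 16.
Longest linear sequence: 14 steps (steps 1–8, 10–12, 14–16); steps 9 and 13 prepare the two side partners.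

**Steps most likely to fail**

1. Step 6 (cycloaddition). The ynol ether may oligomerise or be hydrated before it adds to the pyranone, or it may add stepwise across C5=C6 in a [2+2] sense, and the para orientation may erode if bonding becomes less polarised at high temperature. Fallback: set out from phenol 5 and form the diaryl ether by nucleophilic aromatic substitution on 4-fluorobenzaldehyde (K2CO3, DMF, 110 °C) to give 4-[2,4-bis(benzyloxy)-6-(methoxymethoxy)phenoxy]benzaldehyde F1. Reduction with NaBH4 (MeOH/THF, 0 °C) then returns to the route at alcohol 15.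

2. Step 10 (lithiation and acylation). Metalation may be incomplete or partly mis-sited. Acyl transfer may also fail, because the hindered, strongly basic aryllithium can deprotonate the N-methoxy group of the Weinreb amide or add in a 1,4 sense, and the liberated amine can add to the ynone on warming. Fallback: set out from 16, metalate as before and trap with the small electrophile DMF (water quench) to give 4,6-bis(benzyloxy)-3-(4-{[(tert-butyldimethylsilyl)oxy]methyl}phenoxy)-2-(methoxymethoxy)benzaldehyde F2. Add the lithium acetylide of 1-ethynyl-4-methoxybenzene (n-BuLi, THF, −78 °C; water quench) to give racemic 1-[4,6-bis(benzyloxy)-3-(4-{[(tert-butyldimethylsilyl)oxy]methyl}phenoxy)-2-(methoxymethoxy)phenyl]-3-(4-methoxyphenyl)prop-2-yn-1-ol F3, and oxidise with MnO2 (CH2Cl2, rt) to return to the route at ynone 21. This fallback still depends on the same metalation and answers only the acyl-transfer failure.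

3. Step 14 (Claisen–Schmidt condensation). Hydroxide may attack C2 of the pyranone already present in unit 1 and open that ring, while the aldol condensation of the hindered, doubly ortho-substituted ketone enolate is slow. Fallback: set out from aldehyde 24 and build unit 2 by a Baker–Venkataraman sequence. Pinnick oxidation (NaClO2, NaH2PO4, 2-methyl-2-butene, t-BuOH/H2O) gives 4-{[5,7-bis(benzyloxy)-2-(4-methoxyphenyl)-4-oxo-4H-chromen-8-yl]oxy}benzoic acid F4. Esterification with the phenol of 26 (N,N'-dicyclohexylcarbodiimide, DMAP, CH2Cl2) gives 2-acetyl-3-(benzyloxy)-5-methoxyphenyl 4-{[5,7-bis(benzyloxy)-2-(4-methoxyphenyl)-4-oxo-4H-chromen-8-yl]oxy}benzoate F5. Acyl transfer with LiN(SiMe3)2 (THF, −78 → 0 °C; AcOH quench) gives 1-[2-(benzyloxy)-6-hydroxy-4-methoxyphenyl]-3-(4-{[5,7-bis(benzyloxy)-2-(4-methoxyphenyl)-4-oxo-4H-chromen-8-yl]oxy}phenyl)propane-1,3-dione F6. Cyclodehydration (TsOH·H2O, PhMe, 80 °C) returns to the route at tribenzyl biflavone 29, so steps 14 and 15 are bypassed.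

**Further compounds**
F1 | step 6 | 4-[2,4-bis(benzyloxy)-6-(methoxymethoxy)phenoxy]benzaldehyde | O=Cc1ccc(Oc2c(OCOC)cc(OCc3ccccc3)cc2OCc2ccccc2)cc1
F2 | step 10 | 4,6-bis(benzyloxy)-3-(4-{[(tert-butyldimethylsilyl)oxy]methyl}phenoxy)-2-(methoxymethoxy)benzaldehyde | CC(C)(C)[Si](C)(C)OCc1ccc(Oc2c(OCOC)c(C=O)c(OCc3ccccc3)cc2OCc2ccccc2)cc1
F3 | step 10 | 1-[4,6-bis(benzyloxy)-3-(4-{[(tert-butyldimethylsilyl)oxy]methyl}phenoxy)-2-(methoxymethoxy)phenyl]-3-(4-methoxyphenyl)prop-2-yn-1-ol (racemic) | CC(C)(C)[Si](C)(C)OCc1ccc(Oc2c(OCOC)c(C(O)C#Cc3ccc(OC)cc3)c(OCc3ccccc3)cc2OCc2ccccc2)cc1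
F4 | step 14 | 4-{[5,7-bis(benzyloxy)-2-(4-methoxyphenyl)-4-oxo-4H-chromen-8-yl]oxy}benzoic acid | COc1ccc(-c2cc(=O)c3c(OCc4ccccc4)cc(OCc4ccccc4)c(Oc4ccc(C(=O)O)cc4)c3o2)cc1
F5 | step 14 | 2-acetyl-3-(benzyloxy)-5-methoxyphenyl 4-{[5,7-bis(benzyloxy)-2-(4-methoxyphenyl)-4-oxo-4H-chromen-8-yl]oxy}benzoate | COc1ccc(-c2cc(=O)c3c(OCc4ccccc4)cc(OCc4ccccc4)c(Oc4ccc(C(=O)Oc5cc(OC)cc(OCc6ccccc6)c5C(C)=O)cc4)c3o2)cc1
F6 | step 14 | 1-[2-(benzyloxy)-6-hydroxy-4-methoxyphenyl]-3-(4-{[5,7-bis(benzyloxy)-2-(4-methoxyphenyl)-4-oxo-4H-chromen-8-yl]oxy}phenyl)propane-1,3-dione | COc1ccc(-c2cc(=O)c3c(OCc4ccccc4)cc(OCc4ccccc4)c(Oc4ccc(C(=O)CC(=O)c5c(O)cc(OC)cc5OCc5ccccc5)cc4)c3o2)cc1
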